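Assumption: positions are named by germacranolide numbering (C1–C10 ring, C11–C13 lactone side, C14 on C10, C15 on C4), and the listed small starting materials are taken as commercially available.

## Retrosynthetic overview

1. Target 32 ⇐ 1(10)-alkene 31 by peripheral epoxidation (oxirane formed last); 31 ⇐ 8α-alcohol 26 + epoxy acid 29 by esterification with inversion at C8.
2. Key step: 26 ⇐ seco-aldehyde 23 by C7–C8 bond formation. A samarium ketyl radical at C8 adds 10-exo to C7 of the butenolide and the C13 acetate is expelled, which closes the ten-membered ring and unveils the 11(13)-methylene.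
3. 23 ⇐ C3–C4 asymmetric Ni/Cr coupling of (Z)-alkenyl iodide butenolide 11 with β,γ-unsaturated aldehyde 18, then isovalerate at O3 and oxidation at C8.
4. 11 ⇐ ring-closing metathesis of the 2-(acetoxymethyl)acrylate of iodo dienol 6 (from acrolein + propynyl Grignard, kinetic resolution, trans-hydroalumination/iodination); 18 ⇐ but-3-yn-1-ol (carboalumination, oxirane).
5. Ring order: lactone (metathesis) → ten-membered carbocycle (radical) → oxirane.

## Route

Step 1
Reactants: 1 prop-2-enal (acrolein); 2 prop-1-yn-1-ylmagnesium bromide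
Product: 3 rac-hex-1-en-4-yn-3-ol
Conditions: THF, −78 → 0 °C; aq NH4Cl
Reagents that add atoms: none
Why: Grignard 1,2-addition of the alkynyl nucleophile to the enal carbonyl gives the vinyl alkynyl carbinol that carries C4–C7 and C15.

Step 2
Reactants: 3 rac-hex-1-en-4-yn-3-ol
Product: 4 (3S)-hex-1-en-4-yn-3-ol
Conditions: Ti(OiPr)4 (10 mol%), L-(+)-diisopropyl tartrate (15 mol%), t-BuOOH (0.6 equiv), 4 Å MS, CH2Cl2, −20 °C, to about 55–60% conversion
Reagents that add atoms: none
Why: Sharpless kinetic resolution; with the L-(+)-tartrate the enantiomer spatially equivalent to an (S)-alkyl vinyl carbinol, here (R)-3 because alkynyl outranks vinyl, is epoxidised fast, so (S)-4 (the future C6 centre) is recovered in high ee.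

Step 3
Reactants: 4 (3S)-hex-1-en-4-yn-3-ol
Product: 6 (3S,4Z)-5-iodohexa-1,4-dien-3-ol, via cyclic alkenylalanate 5 (not isolated)
Conditions: NaAlH2(OCH2CH2OMe)2, THF, 0 °C → rt; then EtOAc; I2, −78 → 0 °C
Reagents that add atoms: iodine, II
Why: Alkoxide-directed trans-hydroalumination of the propargylic alcohol puts H on the proximal and Al on the distal alkyne carbon, and iodinolysis with retention gives the iodide cis to the carbinol carbon, which fixes the later 4Z geometry.

Step 4
Reactants: 7 2-(bromomethyl)prop-2-enoic acid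
Product: 8 2-(acetoxymethyl)prop-2-enoic acid
Conditions: NaOAc (4 equiv), AcOH, 60 °C
Reagents that add atoms: sodium acetate, CC(=O)[O-].[Na+]
Why: Allylic substitution of bromide by acetate (direct and allyl-shifted attack give the same product) installs the leaving group needed at C13.

Step 5
Reactants: 8 2-(acetoxymethyl)prop-2-enoic acid; 6 (3S,4Z)-5-iodohexa-1,4-dien-3-ol
Product: 10 (3S,4Z)-5-iodohexa-1,4-dien-3-yl 2-(acetoxymethyl)prop-2-enoate, via acid chloride 9 (not isolated)
Conditions: 8, (COCl)2, cat. DMF, CH2Cl2, 0 °C → rt; concentrate; then 6, pyridine, CH2Cl2, −20 → 0 °C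
Reagents that add atoms: none
Why: Acylation of the secondary alcohol through the acid chloride under mild pyridine conditions (no nucleophilic amine catalyst that could attack the acetoxymethyl acrylate) leaves the carbinol configuration untouched.

Step 6
Reactants: 10 (3S,4Z)-5-iodohexa-1,4-dien-3-yl 2-(acetoxymethyl)prop-2-enoate
Product: 11 [(5S)-5-[(1Z)-2-iodoprop-1-en-1-yl]-2-oxo-2,5-dihydrofuran-3-yl]methyl acetate
Conditions: second-generation Grubbs catalyst RuCl2(=CHPh)(H2IMes)(PCy3) (5 mol%), CH2Cl2 (5 mM), 40 °C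
Reagents that add atoms: none
Why: Ring-closing metathesis of the terminal vinyl group with the 1,1-disubstituted acrylate forms the butenolide (C7=C11) with loss of ethene, the trisubstituted iodoalkene being inert.

Step 7
Reactants: 12 but-3-yn-1-ol
Product: 13 (but-3-yn-1-yloxy)triethylsilane
Conditions: Et3SiCl, imidazole, CH2Cl2, 0 °C → rt
Reagents that add atoms: chlorotriethylsilane, CC[Si](CC)(CC)Cl
Why: Silyl ether formation differentiates the future C8 oxygen from the C3 terminus created in step 8.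

Step 8
Reactants: 13 (but-3-yn-1-yloxy)triethylsilane; 14 oxirane
Product: 17 (3E)-4-methyl-6-(triethylsilyloxy)hex-3-en-1-ol, via alkenyldimethylalane 15 (not isolated), via lithium alkenylalanate 16 (not isolated)
Conditions: Me3Al, Cp2ZrCl2 (25 mol%), CH2Cl2, 0 °C → rt; evaporate; THF, n-BuLi, −78 → 0 °C; oxirane, −30 °C → rt; aq Rochelle salt
Reagents that add atoms: trimethylaluminium, C[Al](C)C
Why: Negishi zirconium-catalysed syn-carboalumination places the C14 methyl on the internal carbon and Al on the terminus, and the derived alanate opens oxirane with retention, which sets the 1(10)E alkene and adds C2–C3.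

Step 9
Reactants: 17 (3E)-4-methyl-6-(triethylsilyloxy)hex-3-en-1-ol
Product: 18 (3E)-4-methyl-6-(triethylsilyloxy)hex-3-enal
Conditions: Dess–Martin periodinane, NaHCO3, CH2Cl2, 0 °C; used at once
Reagents that add atoms: none
Why: Buffered Dess–Martin oxidation gives the β,γ-unsaturated aldehyde without base, so the alkene does not move into conjugation.

Step 10
Reactants: 11 [(5S)-5-[(1Z)-2-iodoprop-1-en-1-yl]-2-oxo-2,5-dihydrofuran-3-yl]methyl acetate; 18 (3E)-4-methyl-6-(triethylsilyloxy)hex-3-enal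
Product: 19 [(5R)-5-[(1Z,3S,5E)-3-hydroxy-2,6-dimethyl-8-(triethylsilyloxy)octa-1,5-dien-1-yl]-2-oxo-2,5-dihydrofuran-3-yl]methyl acetate
Conditions: CrCl2 (10 mol%), valinol-derived aryl-oxazoline sulfonamide ligand (Kishi type, 12 mol%), 1,8-bis(dimethylamino)naphthalene (12 mol%), NiCl2(2,9-dimethyl-1,10-phenanthroline) (2 mol%), Mn powder, Cp2ZrCl2, LiCl, MeCN, rt
Reagents that add atoms: none
Why: Catalytic asymmetric Nozaki–Hiyama–Kishi coupling; zerovalent nickel inserts into the alkenyl iodide with retention of the Z geometry, and the ligand-bound alkenyl trivalent-chromium species adds to the aldehyde under catalyst control (ligand antipode chosen to give 3S), while lactone, acetate and silyl ether are inert.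

Step 11
Reactants: 19 [(5R)-5-[(1Z,3S,5E)-3-hydroxy-2,6-dimethyl-8-(triethylsilyloxy)octa-1,5-dien-1-yl]-2-oxo-2,5-dihydrofuran-3-yl]methyl acetate; 20 3-methylbutanoyl chloride
Product: 21 (1Z,3S,5E)-1-[(2R)-4-(acetoxymethyl)-5-oxo-2,5-dihydrofuran-2-yl]-2,6-dimethyl-8-(triethylsilyloxy)octa-1,5-dien-3-yl 3-methylbutanoate
Conditions: pyridine, CH2Cl2, 0 °C
Reagents that add atoms: none
Why: O-acylation of the only free hydroxyl installs the C3 isovalerate with retention; pyridine is too weak a base to epimerise the γ-position of the butenolide.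

Step 12
Reactants: 21 (1Z,3S,5E)-1-[(2R)-4-(acetoxymethyl)-5-oxo-2,5-dihydrofuran-2-yl]-2,6-dimethyl-8-(triethylsilyloxy)octa-1,5-dien-3-yl 3-methylbutanoate
Product: 23 (1Z,3S,5E)-1-[(2R)-4-(acetoxymethyl)-5-oxo-2,5-dihydrofuran-2-yl]-2,6-dimethyl-8-oxoocta-1,5-dien-3-yl 3-methylbutanoate, via primary alcohol 22 (not isolated)
Conditions: 2-iodoxybenzoic acid (IBX, 3 equiv), DMSO, rt; used at once
Reagents that add atoms: none
Why: IBX in DMSO cleaves primary triethylsilyl ethers and oxidises the released alcohol in the same pot, giving the C8 aldehyde without an amine base that could shift the 1(10)-alkene or epimerise C6.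

Step 13
Reactants: 23 (1Z,3S,5E)-1-[(2R)-4-(acetoxymethyl)-5-oxo-2,5-dihydrofuran-2-yl]-2,6-dimethyl-8-oxoocta-1,5-dien-3-yl 3-methylbutanoate
Product: 26 (3aR,4S,6E,9S,10Z,11aR)-4-hydroxy-6,10-dimethyl-3-methylidene-2-oxo-2,3,3a,4,5,8,9,11a-octahydrocyclodeca[b]furan-9-yl 3-methylbutanoate, via samarium ketyl radical 24 (not isolated), via macrocyclic samarium enolate 25 (not isolated)
Conditions: SmI2 (3 equiv), degassed THF, 0 °C, 23 added over 6 h (final 2 mM); aq NaHCO3
Reagents that add atoms: none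
Why: Proposed new method: SmI2 without HMPA reduces the aldehyde in preference to the butenolide, the C8 ketyl radical closes the ring by 10-exo addition to C7 anti to the C5 substituent (trans 6,7-lactone, 7R), the C11 radical is reduced to the samarium enolate and expels acetate (E1cB) to give the 11(13)-methylene, and C8 is expected as 8S (OH trans to C11) with the O–SmI2 group outside the ring next to the chelating C13 acetate; the closest known reactions are anti-selective SmI2 ketyl–olefin cyclisations onto unsaturated esters and lactones and radical addition–elimination on 2-(acyloxymethyl)acrylates.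

Step 14
Reactants: 27 (2E)-2-methylbut-2-en-1-ol
Product: 28 [(2S,3S)-2,3-dimethyloxiran-2-yl]methanol
Conditions: Ti(OiPr)4 (5 mol%), L-(+)-diethyl tartrate (6 mol%), t-BuOOH, 4 Å MS, CH2Cl2, −20 °C
Reagents that add atoms: tert-butyl hydroperoxide, CC(C)(C)OO
Why: Sharpless asymmetric epoxidation; the L-(+)-tartrate catalyst delivers oxygen to the face that gives the (2S,3S)-epoxy alcohol, with the E-alkene geometry transferred to the cis-dimethyl oxirane.

Step 15
Reactants: 28 [(2S,3S)-2,3-dimethyloxiran-2-yl]methanol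
Product: 29 (2R,3S)-2,3-dimethyloxirane-2-carboxylic acid
Conditions: TEMPO (20 mol%), PhI(OAc)2 (2.2 equiv), MeCN/H2O, rt
Reagents that add atoms: water, O
Why: Oxoammonium oxidation of the primary alcohol through the aldehyde hydrate gives the glycidic acid without touching the oxirane; the C2 descriptor changes from S to R only because the CIP ranking changes.

Step 16
Reactants: 26 (3aR,4S,6E,9S,10Z,11aR)-4-hydroxy-6,10-dimethyl-3-methylidene-2-oxo-2,3,3a,4,5,8,9,11a-octahydrocyclodeca[b]furan-9-yl 3-methylbutanoate; 29 (2R,3S)-2,3-dimethyloxirane-2-carboxylic acid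
Product: 31 (3aR,4R,6E,9S,10Z,11aR)-6,10-dimethyl-3-methylidene-9-(3-methylbutanoyloxy)-2-oxo-2,3,3a,4,5,8,9,11a-octahydrocyclodeca[b]furan-4-yl (2R,3S)-2,3-dimethyloxirane-2-carboxylate, via alkoxyphosphonium carboxylate 30 (not isolated)
Conditions: PPh3, diisopropyl azodicarboxylate (premixed), toluene, 0 °C → rt
Reagents that add atoms: none
Why: Mitsunobu esterification; the carboxylate of the fairly acidic epoxy acid displaces the C8 oxyphosphonium group by SN2, so the 8α-alcohol becomes the 8β (8R) ester in the acylation step itself.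

Step 17
Reactants: 31 (3aR,4R,6E,9S,10Z,11aR)-6,10-dimethyl-3-methylidene-9-(3-methylbutanoyloxy)-2-oxo-2,3,3a,4,5,8,9,11a-octahydrocyclodeca[b]furan-4-yl (2R,3S)-2,3-dimethyloxirane-2-carboxylate
Product: 32 (1R,3S,4Z,6R,7R,8R,10R)-1,10-epoxy-3-(3-methylbutanoyloxy)-8-{[(2R,3S)-2,3-dimethyloxiran-2-yl]carbonyloxy}germacra-4,11(13)-dien-12,6-olide (CNP0167461.4)
Conditions: mCPBA (1.1 equiv), NaHCO3, CH2Cl2, 0 °C
Reagents that add atoms: 3-chloroperbenzoic acid, OOC(=O)c1cccc(Cl)c1
Why: Prilezhaev epoxidation picks the electron-rich 1(10)-alkene over the 4,5-alkene (flanked by two acyloxy carbons) and the conjugated methylene, and attack on the exposed outer face of the E-cycloalkene gives the trans 1β,10α-epoxide (1R,10R), as is usual for germacranolides.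

## Compound list

1 | prop-2-enal (acrolein) | C=CC=O | starting material
2 | prop-1-yn-1-ylmagnesium bromide | CC#C[Mg]Br | starting material
3 | rac-hex-1-en-4-yn-3-ol | C=CC(O)C#CC | intermediate
4 | (3S)-hex-1-en-4-yn-3-ol | C=C[C@H](O)C#CC | intermediate
5 | sodium (5S)-2,2-bis(2-methoxyethoxy)-3-methyl-5-vinyl-2,5-dihydro-1,2-oxaluminol-2-uide (cyclic alkenylalanate) | [Na+].C=C[C@H]1C=C(C)[Al-](OCCOC)(OCCOC)O1 | intermediate (not isolated)
6 | (3S,4Z)-5-iodohexa-1,4-dien-3-ol | C=C[C@H](O)/C=C(/C)I | intermediate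
7 | 2-(bromomethyl)prop-2-enoic acid | C=C(CBr)C(=O)O | starting material
8 | 2-(acetoxymethyl)prop-2-enoic acid | CC(=O)OCC(=C)C(=O)O | intermediate
9 | 2-(acetoxymethyl)prop-2-enoyl chloride | CC(=O)OCC(=C)C(=O)Cl | intermediate (not isolated)
10 | (3S,4Z)-5-iodohexa-1,4-dien-3-yl 2-(acetoxymethyl)prop-2-enoate | CC(=O)OCC(=C)C(=O)O[C@@H](C=C)/C=C(/C)I | intermediate
11 | [(5S)-5-[(1Z)-2-iodoprop-1-en-1-yl]-2-oxo-2,5-dihydrofuran-3-yl]methyl acetate | O=C1O[C@H](/C=C(/C)I)C=C1COC(C)=O | intermediate
12 | but-3-yn-1-ol | C#CCCO | starting material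
13 | (but-3-yn-1-yloxy)triethylsilane | C#CCCO[Si](CC)(CC)CC | intermediate
14 | oxirane | C1CO1 | starting material
15 | dimethyl[(1E)-2-methyl-4-(triethylsilyloxy)but-1-en-1-yl]alane | C[Al](C)/C=C(\C)CCO[Si](CC)(CC)CC | intermediate (not isolated)
16 | lithium butyl(dimethyl)[(1E)-2-methyl-4-(triethylsilyloxy)but-1-en-1-yl]alanate | [Li+].CCCC[Al-](C)(C)/C=C(\C)CCO[Si](CC)(CC)CC | intermediate (not isolated)
17 | (3E)-4-methyl-6-(triethylsilyloxy)hex-3-en-1-ol | OCC/C=C(\C)CCO[Si](CC)(CC)CC | intermediate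
18 | (3E)-4-methyl-6-(triethylsilyloxy)hex-3-enal | O=CC/C=C(\C)CCO[Si](CC)(CC)CC | intermediate
19 | [(5R)-5-[(1Z,3S,5E)-3-hydroxy-2,6-dimethyl-8-(triethylsilyloxy)octa-1,5-dien-1-yl]-2-oxo-2,5-dihydrofuran-3-yl]methyl acetate | O=C1O[C@H](/C=C(/C)[C@@H](O)C/C=C(\C)CCO[Si](CC)(CC)CC)C=C1COC(C)=O | intermediate
20 | 3-methylbutanoyl chloride (isovaleryl chloride) | CC(C)CC(=O)Cl | starting material
21 | (1Z,3S,5E)-1-[(2R)-4-(acetoxymethyl)-5-oxo-2,5-dihydrofuran-2-yl]-2,6-dimethyl-8-(triethylsilyloxy)octa-1,5-dien-3-yl 3-methylbutanoate | O=C1O[C@H](/C=C(/C)[C@@H](OC(=O)CC(C)C)C/C=C(\C)CCO[Si](CC)(CC)CC)C=C1COC(C)=O | intermediate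
22 | (1Z,3S,5E)-1-[(2R)-4-(acetoxymethyl)-5-oxo-2,5-dihydrofuran-2-yl]-8-hydroxy-2,6-dimethylocta-1,5-dien-3-yl 3-methylbutanoate | O=C1O[C@H](/C=C(/C)[C@@H](OC(=O)CC(C)C)C/C=C(\C)CCO)C=C1COC(C)=O | intermediate (not isolated)
23 | (1Z,3S,5E)-1-[(2R)-4-(acetoxymethyl)-5-oxo-2,5-dihydrofuran-2-yl]-2,6-dimethyl-8-oxoocta-1,5-dien-3-yl 3-methylbutanoate | O=C1O[C@H](/C=C(/C)[C@@H](OC(=O)CC(C)C)C/C=C(\C)CC=O)C=C1COC(C)=O | intermediate
24 | C8-centred ketyl radical of 23 with O-bound diiodosamarium (trivalent samarium) | O=C1O[C@H](/C=C(/C)[C@@H](OC(=O)CC(C)C)C/C=C(\C)C[CH]O[Sm](I)I)C=C1COC(C)=O | intermediate (not isolated)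
25 | ring-closed bis(diiodosamarium) species: C8 alkoxide and C12 lactone enolate, C13 acetate still in place | CC(=O)OCC1=C(O[Sm](I)I)O[C@@H]2/C=C(/C)[C@@H](OC(=O)CC(C)C)C/C=C(\C)C[C@H](O[Sm](I)I)[C@@H]12 | intermediate (not isolated)
26 | (3aR,4S,6E,9S,10Z,11aR)-4-hydroxy-6,10-dimethyl-3-methylidene-2-oxo-2,3,3a,4,5,8,9,11a-octahydrocyclodeca[b]furan-9-yl 3-methylbutanoate (8α-hydroxy heliangolide) | C=C1C(=O)O[C@@H]2/C=C(/C)[C@@H](OC(=O)CC(C)C)C/C=C(\C)C[C@H](O)[C@@H]12 | intermediate
27 | (2E)-2-methylbut-2-en-1-ol | C/C=C(\C)CO | starting material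
28 | [(2S,3S)-2,3-dimethyloxiran-2-yl]methanol | OC[C@]1(C)O[C@H]1C | intermediate
29 | (2R,3S)-2,3-dimethyloxirane-2-carboxylic acid | OC(=O)[C@]1(C)O[C@H]1C | intermediate
30 | C8-O-triphenylphosphonium derivative of 26 paired with the carboxylate of 29 | C=C1C(=O)O[C@@H]2/C=C(/C)[C@@H](OC(=O)CC(C)C)C/C=C(\C)C[C@H](O[P+](c3ccccc3)(c3ccccc3)c3ccccc3)[C@@H]12.[O-]C(=O)[C@]1(C)O[C@H]1C | intermediate (not isolated)
31 | (3aR,4R,6E,9S,10Z,11aR)-6,10-dimethyl-3-methylidene-9-(3-methylbutanoyloxy)-2-oxo-2,3,3a,4,5,8,9,11a-octahydrocyclodeca[b]furan-4-yl (2R,3S)-2,3-dimethyloxirane-2-carboxylate | C=C1C(=O)O[C@@H]2/C=C(/C)[C@@H](OC(=O)CC(C)C)C/C=C(\C)C[C@@H](OC(=O)[C@]3(C)O[C@H]3C)[C@@H]12 | intermediate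
32 | (1R,3S,4Z,6R,7R,8R,10R)-1,10-epoxy-3-(3-methylbutanoyloxy)-8-{[(2R,3S)-2,3-dimethyloxiran-2-yl]carbonyloxy}germacra-4,11(13)-dien-12,6-olide | C=C1C(=O)O[C@@H]2/C=C(/C)[C@@H](OC(=O)CC(C)C)C[C@H]3O[C@]3(C)C[C@@H](OC(=O)[C@]3(C)O[C@H]3C)[C@@H]12 | target

## Step count and risks

Total steps: 17. Longest linear sequence: 11 (steps 1, 2, 3, 5, 6, 10, 11, 12, 13, 16, 17).

**Step 13 (radical macrocyclisation) is the most likely to fail.** The ketyl may be reduced or dimerise before the ten-membered ring closes, or SmI2 may attack the butenolide first. The fallback sets out from aldehyde 23 and comes back at alcohol 26, using the same C13 acetate in a polar, metal-templated closure. Pd(PPh3)4 (zerovalent palladium, 5 mol%) ionises the allylic acetate, and InI (monovalent indium) converts the π-allyl complex into an allylindium reagent. Under high dilution in THF this reagent adds through its γ-carbon C7 to the C8 aldehyde in a closed six-membered transition state. That forms the same C7–C8 bond and the same exocyclic methylene, and is expected to give the same 7,8-trans (8α-hydroxy) relationship. No new isolated compound is involved.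

**Step 16 (Mitsunobu inversion) is the second risk.** C8 is hindered, the phosphine can add to the methylene lactone, and elimination or participation by the 1(10)-alkene may compete. The fallback sets out from 26 and comes back at 31 and avoids phosphine. Chloromethanesulfonyl chloride and pyridine convert 26 into the 8α-chloromethanesulfonate of 26 F2. Acid 29 is converted with Cs2CO3 into cesium (2R,3S)-2,3-dimethyloxirane-2-carboxylate F3. Displacement of F2 by F3 with 18-crown-6 in toluene at 50 °C gives 31 with inversion.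

**Step 10 (catalyst-controlled C3 stereocentre) is the third risk.** If the chiral ligand gives poor selectivity, the coupling of 11 and 18 is run without it (CrCl2, cat. NiCl2, DMSO) and 19 is taken as a C3 epimer mixture. The fallback sets out from that 19 and comes back at 19. Buffered Dess–Martin oxidation gives the Z-enone [(5R)-5-[(1Z,5E)-2,6-dimethyl-3-oxo-8-(triethylsilyloxy)octa-1,5-dien-1-yl]-2-oxo-2,5-dihydrofuran-3-yl]methyl acetate F1. Reduction with (R)-2-methyl-CBS-oxazaborolidine and catecholborane in toluene at −78 °C, with the alkenyl group acting as the large substituent, returns (3S)-19.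

## Further compounds

F1 | step 10 | [(5R)-5-[(1Z,5E)-2,6-dimethyl-3-oxo-8-(triethylsilyloxy)octa-1,5-dien-1-yl]-2-oxo-2,5-dihydrofuran-3-yl]methyl acetate | O=C1O[C@H](/C=C(/C)C(=O)C/C=C(\C)CCO[Si](CC)(CC)CC)C=C1COC(C)=O
F0 | step 13 | none | none
F2 | step 16 | 8α-chloromethanesulfonate of 26 | C=C1C(=O)O[C@@H]2/C=C(/C)[C@@H](OC(=O)CC(C)C)C/C=C(\C)C[C@H](OS(=O)(=O)CCl)[C@@H]12
F3 | step 16 | cesium (2R,3S)-2,3-dimethyloxirane-2-carboxylate | [Cs+].[O-]C(=O)[C@]1(C)O[C@H]1C
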